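(The data were generated by integration with constants of no real substance, noise included.)

**The question.** Target grows in these runs as substrate is used, so the question for this flask is how much substrate still stands when dosing ends.

| setting | Tuesday's | Thursday's | Sunday's | flask |
|---|---|---|---|---|
| substrate | 0.065 M (fed, over 40 h) | 0.065 M (fed, over 40 h) | 0.13 M (fed, over 40 h) | 0.065 M (fed, over 40 h) |
| acid | 1.3 mM | 2.9 mM | 1.95 mM | 1.95 mM |
| remark | run made earlier | run made earlier | run made earlier |  |
| time |  |  |  | 40 h |

| run | time / h | substrate / % | target / % |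
|---|---|---|---|
| Tuesday's | 5.00 | 11.2 | 0.5 |
| Tuesday's | 10.0 | 22.0 | 2.7 |
| Tuesday's | 15.0 | 30.0 | 7.1 |
| Tuesday's | 20.0 | 39.3 | 10.5 |
| Tuesday's | 25.0 | 44.9 | 15.9 |
| Thursday's | 2.00 | 5.3 | 0.7 |
| Thursday's | 4.00 | 8.8 | 0.5 |
| Thursday's | 6.00 | 11.7 | 2.6 |
| Thursday's | 12.0 | 22.3 | 8.0 |
| Thursday's | 25.0 | 34.2 | 26.6 |
| Sunday's | 5.00 | 11.2 | 1.1 |
| Sunday's | 10.0 | 21.1 | 4.1 |
| Sunday's | 15.0 | 28.6 | 7.9 |
| Sunday's | 20.0 | 34.2 | 14.5 |
| Sunday's | 25.0 | 38.9 | 20.5 |

(readings scatter by 0.5 percentage points)

- acid is the free proton; pH is minus the decimal logarithm of its molar concentration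
- percentages count the whole charge, also what has not yet gone in

1. part of the substrate that has reacted at 40 h
2. pH of the solution at 40 h

**Nearest run.** Sunday's run has the flask's acid, 1.95 mM, and twice the flask's substrate. Define k, the pseudo-first-order constant, as the share of the substrate present that reacts per hour. Substrate fed minus substrate found by 25.0 h, divided by the time integral of c(substrate), gives a reading for Sunday's run of k = 0.0412 h⁻¹. Tuesday's run gives 0.0282 h⁻¹. The ratio of these two readings, 1.46, lies close to the acid ratio, 1.50, although the substrate differs as well. So this reckoning assumes that the flask, at Sunday's acid, has Sunday's k.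

**Feed balance.** While the feed lasts, feed and reaction balance at feed over k, by this reckoning a level of 60.7% of the charge. Substrate in the flask approaches that level exponentially with lifetime 24.3 h, shorter than the dosing time. This reckoning therefore leaves 49.0% at 40 h, so 51.0% has reacted.

**The forecast.** It gives 51% reacted and pH 2.7, on the ground that “the rate is first order in substrate and in acid”.

**The result.** The flask gives 50.3% reacted and pH 2.71. With all else held, the part reacted has moved by 5 points at acid of 1.59 mM or 2.38 mM, so the forecast's figure belongs to the charged acid and not to those. At 20.0 h, the reckoning with k gives 34.1% substrate, and the flask holds 35.1%.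

    substrate → weak acid + target (k = 0.00490 h⁻¹)
    substrate + weak acid → side product (k = 0.500 M⁻¹ h⁻¹)
    weak acid → by-product carried off (k = 0.0710 h⁻¹)
    weak acid ⇌ conjugate base + acid, settled at all times (K = 2.00 × 10⁻¹⁰ M)
    substrate + acid → weak acid + acid + target (k = 16.0 M⁻¹ h⁻¹)

**Later reading.** For this flask read at 4.0 d, dosing has ended, and decay with k from the reckoned 49.0% gives 4.88% substrate. The computed flask has 5.3% left, so 94.7% has reacted.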